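Maple's first sample is a poor guide to what its catalyst is worth: maple, charged with 34 mM catalyst against cedar's 5.1 mM, still reads 39.5% of its substrate at 20.0 min, yet at 60.0 min it reads 2.6%.

| setting | cedar | maple | Wednesday's | Monday's | Sunday's | Tuesday's |
|---|---|---|---|---|---|---|
| substrate | 0.36 M | 0.36 M | 0.36 M | 0.36 M | 0.36 M | 0.36 M |
| gas phase | 20 mM (held) | 20 mM (held) | 20 mM (held) | 20 mM (held) | 20 mM (held) | 20 mM (held) |
| catalyst | 5.1 mM | 34 mM | 4.0 mM | 8.0 mM | 15 mM | 30 mM |
| remark | run made earlier | run made earlier |  |  |  |  |
| time |  |  | 2.0 h | 2.0 h | 2.0 h | 2.0 h |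

| run | time / min | target / % | substrate / % |
|---|---|---|---|
| cedar | 20.0 | 16.4 | 84.5 |
| cedar | 40.0 | 29.5 | 69.4 |
| cedar | 60.0 | 41.9 | 58.9 |
| cedar | 80.0 | 51.6 | 47.0 |
| cedar | 90.0 | 57.6 | 43.7 |
| cedar | 120 | 69.5 | 32.8 |
| maple | 20.0 | 59.3 | 39.5 |
| maple | 40.0 | 87.4 | 12.4 |
| maple | 60.0 | 97.2 | 2.6 |
| maple | 80.0 | 98.7 | 1.9 |
| maple | 90.0 | 100.3 | 0 |
| maple | 120 | 101.9 | 0.4 |

(standard deviation of a reading: 1 percentage point)

1. amount of target at the end, in percent of the substrate charged for Wednesday's, Monday's, Sunday's, Tuesday's, in this order
2. how that number moves from the first to the last of them (hardly changes / rises, then falls / rises all the way / falls all the way / falls, then rises)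

- the earlier runs were read with a standard deviation of 1 percentage point
- at the start none of the gas phase is in solution
- "hardly changes" means that all values lie within two and a half points (for a concentration: within two and a half percent of the largest)

In cedar, substrate and target add up to 101% at 60.0 min, so my reckoning takes target as what substrate has lost. It freezes what cannot be read, the gas in solution. If that stays nearly constant, substrate loses a fixed fraction per minute (pseudo-first-order). Cedar's last reading then gives 74.6 min, the time in which substrate halves at cedar's catalyst, a reading with its scatter. At 60.0 min this time gives 57.3% substrate, and cedar reads 58.9%.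

Next, let the halving time shorten in proportion to catalyst. In 2.0 h, Wednesday's then makes 1.26 halvings, Monday's 2.52, Sunday's 4.73 and Tuesday's 9.46. The targets are 58.3%, 82.6%, 96.2% and 99.9%.

The weak link is that proportion at high catalyst. At 40.0 min this schedule leaves maple 8.40% substrate, but maple reads more than that, 12.4%, a lag of 0.562 halvings, itself a reading with its scatter. Tuesday's carries less catalyst than maple, so taking that lag off Tuesday's is an estimate; it gives 99.8%, and my row still climbs from flask to flask.

The forecast gives 59.5%, 83%, 96% and 99.7%, shape rises all the way, on the view that “gas supply limits the rate at high substrate and catalyst”. At Wednesday's it stands 1.2 percentage points above mine.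

The flasks give 58.8%, 82.4%, 96.0% and 99.8%: the target rises all the way.

    gas phase ⇌ dissolved gas, rate k1*(csat - [dissolved gas]) (kL = 1.91 min⁻¹)
    substrate + dissolved gas + catalyst → catalyst + target (k = 97.9 M⁻² min⁻¹)
    2 dissolved gas → self-condensation product (k = 0.304 M⁻¹ min⁻¹)

Wednesday's also makes self-condensation product, but that step makes no difference to its target, and its dissolved gas stands at 94.9% of saturation at 1.00 h. The halving time gives Wednesday's 64.6% substrate at 1.00 h, and the flask holds 64.6%. With maple's lag it gives Tuesday's 5.56% at 1.00 h, and that flask holds 5.21%.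

(The readings stem from a simulated flask for substances that don't exist; scatter was added.)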